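The runs stem from a simulated flask for an exercise, noise included.

In a one-step world, starting material simply turns into target, and each later reading stands above the one before.

all flasks: starting material 1.5 M
- cedar: catalyst 4.3 mol%; temperature 65 °C; run made earlier
- elm: catalyst 9.6 mol%; temperature 98 °C; run made earlier
- Thursday's: catalyst 6.4 mol%; temperature 110 °C; time 4.0 h
- Tuesday's: catalyst 6.4 mol%; temperature 80 °C; time 4.0 h
- Saturday's: catalyst 6.4 mol%; temperature 50 °C; time 4.0 h

| run | time / h | target / % |
|---|---|---|
| cedar | 4.00 | 7 |
| cedar | 8.00 | 6 |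
| cedar | 12.0 | 9 |
| cedar | 15.0 | 7 |
| cedar | 20.0 | 8 |
| cedar | 25.0 | 7 |
| elm | 0.833 | 24 |
| elm | 1.50 | 19 |
| elm | 2.50 | 24 |
| elm | 4.00 | 23 |
| elm | 5.00 | 24 |

(readings scatter by 2 percentage points)

- which flask leads in amount of target, in percent of the starting material charged ("all alike" within 1.5 percentage points) (Thursday's / Tuesday's / Saturday's / all alike)
- how much target is there at the end, in percent of the starting material charged: Thursday's
- how much target is there at the end, in percent of the starting material charged: Tuesday's
- how much target is there at the end, in percent of the starting material charged: Saturday's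

- a reading or a percentage of target counts all its forms, free or not

These readings do not climb. Cedar lies flat around 7.33% from its first reading at 4.00 h, and elm lies flat around 22.8% from 0.833 h, with a scatter of 2 percentage points.

So what does a flat mean? Cedar gives 0.0791 and elm 0.295 for what I call the standing ratio, target at the flat divided by the rest of the charge, an apparent equilibrium constant.

Does that ratio follow temperature or catalyst? The two runs changed both, but target rose 3.11 times on a load 2.23 times as large, so I lean towards temperature: the ratio grows 3.73 times over 33.0 K.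

Do the new flasks reach their flats? Cedar was flat by the time these flasks are read, and Tuesday's is hotter than cedar, as Thursday's is, so I expect both to stand. Saturday's is colder than cedar, so it may still be moving.

Carrying the ratio along in temperature, I get 0.477 for Thursday's, 0.144 for Tuesday's and 0.0435 for Saturday's. That means 32.3%, 12.6% and 4.17% of target once each flask stands at its flat, with Thursday's first.

The forecast, apart from me at both ends, names Thursday's with 26%, 13% and 6%, and says “I lean towards equilibrium, hedged”.

The flasks give Thursday's first, with 28.1%, 14.6% and 8.67%.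

    target + catalyst ⇌ isomer of the product C + catalyst, rate k1*[catalyst]*[target] forward; the back reaction follows from the equilibrium constant (K = 0.960, k = 8.50 × 10⁻⁵ M⁻¹ s⁻¹, Ea = 82.0 kJ mol⁻¹, ΔH = −35.0 kJ mol⁻¹)
    starting material ⇌ target (K = 1.00, k = 3.90 × 10⁻⁵ s⁻¹, Ea = 106 kJ mol⁻¹, ΔH = −9.00 kJ mol⁻¹)
    target ⇌ isomer of the product A (K = 23.0, k = 2.70 × 10⁻⁴ s⁻¹, Ea = 104 kJ mol⁻¹, ΔH = −62.0 kJ mol⁻¹)
    isomer of the product A ⇌ isomer of the product B (K = 0.570, k = 7.20 × 10⁻⁵ s⁻¹, Ea = 110 kJ mol⁻¹, ΔH = −20.0 kJ mol⁻¹)
    starting material ⇌ dormant form (K = 0.330, k = 1.00 × 10⁻⁵ s⁻¹, Ea = 117 kJ mol⁻¹, ΔH = −67.0 kJ mol⁻¹)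
    catalyst + target ⇌ idle complex (K = 1.30 M⁻¹, k = 1.00 × 10⁻⁴ M⁻¹ s⁻¹, Ea = 92.0 kJ mol⁻¹, ΔH = −82.0 kJ mol⁻¹)
    (constants at 50 °C)

Thursday's stands at a ratio of 0.391 against my 0.477, unchanged over a tenfold time. A flask like Saturday's kept at 65 °C reads 7.43%, a ratio of 0.0803 beside cedar's 0.0791 on another catalyst load. The largest single effect in the gap between Thursday's and Saturday's is what temperature does to the step from target to isomer of the product A: without it, the gap shrinks from 19 points to 1.7 points. Saturday's still holds 54% starting material at 4.00 h, and its target falls to 3.02% after 40.0 h.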